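**Retrosynthetic overview**
1. Feature: C7 is shared by the γ-lactone (O–C6–C7–C11–C12) and the ten-membered ring and lies between the oxygenated carbons C6 and C8. With C6 as ketone and C8 as ester it is an epimerisable β-keto ester α-carbon, so one ketoreductase reduction with dynamic resolution sets C6 and C7, and the hydroxy ester closes the cis-lactone.
2. Target ⇒ late C15 desilylation, C14 oxidation, C8 angeloylation and C11 methylenation ⇒ ten-membered ring by ring-closing metathesis at C1=C10 ⇒ C8–C9 bond by catalyst-controlled 2-(PMB-oxymethyl)allylboration of the lactone C8 aldehyde.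
3. cis-Lactone ester 17 ⇒ racemic 2-acylsuccinate 15 ⇒ dienoic acid 9 + malonate half-ester + methyl bromoacetate. The C4=C5 geometry comes from anti hydroiodination of a 2-ynoate followed by Negishi coupling with butenylzinc bromide.
4. Ring order: γ-lactone first (step 8), ten-membered carbocycle second (step 15).

Key step: step 8

Remark: atoms carry the germacranolide numbers of the target (C1–C15); TBDPS = tert-butyldiphenylsilyl, PMB = 4-methoxybenzyl, TES = triethylsilyl; the ketoreductase is assumed to be the member of a commercial screening panel that gives the (6R,7R) hydroxy diester, and TBDPS is used on O15 because it must survive the acidolysis of the tert-butyl ester.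

Step 1
Reactants: 1 prop-2-yn-1-ol
Product: 2 tert-butyl(diphenyl)(prop-2-yn-1-yloxy)silane
Conditions: TBDPSCl, imidazole, CH2Cl2, 0 °C to rt
Reagents that add atoms: tert-butyl(chloro)diphenylsilane, CC(C)(C)[Si](Cl)(c1ccccc1)c1ccccc1
Why: Imidazole-mediated silylation of a primary alcohol; the TBDPS ether should tolerate the later AcOH/NaI, LiOH and TFA treatments.

Step 2
Reactants: 2 tert-butyl(diphenyl)(prop-2-yn-1-yloxy)silane
Product: 4 methyl 4-(TBDPS-oxy)but-2-ynoate, via lithium acetylide 3 (not isolated)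
Conditions: n-BuLi, THF, −78 °C; ClCO2Me, −78 to 0 °C
Reagents that add atoms: methyl chloroformate, COC(=O)Cl
Why: Deprotonation of the terminal alkyne and C-acylation of the acetylide with a chloroformate is a standard 2-ynoate synthesis; the new carbon is C6.

Step 3
Reactants: 4 methyl 4-(TBDPS-oxy)but-2-ynoate
Product: 5 methyl (2Z)-3-iodo-4-(TBDPS-oxy)but-2-enoate
Conditions: NaI, AcOH, 70 °C
Reagents that add atoms: sodium iodide, [Na+].[I-]
Why: Anti hydroiodination of a 2-ynoate (conjugate addition of iodide, then protonation) should place iodine cis to the ester and the C15 CH2O group trans to it.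

Step 4
Reactants: 5 methyl (2Z)-3-iodo-4-(TBDPS-oxy)but-2-enoate; 6 but-3-en-1-ylzinc bromide
Product: 7 methyl (2E)-3-(TBDPS-oxymethyl)hepta-2,6-dienoate
Conditions: PdCl2(dppf) (5 mol %), THF, 0 °C to rt
Reagents that add atoms: none
Why: Negishi sp2–sp3 coupling of an activated alkenyl iodide proceeds with retention, so the butenyl chain (C3–C1) ends cis to C6 and C15 trans, which is the C4=C5 geometry of the target.

Step 5
Reactants: 7 methyl (2E)-3-(TBDPS-oxymethyl)hepta-2,6-dienoate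
Product: 9 (2E)-3-(TBDPS-oxymethyl)hepta-2,6-dienoic acid, via lithium carboxylate 8 (not isolated)
Conditions: LiOH·H2O, THF/MeOH/H2O, rt; 1 M HCl to pH 3
Reagents that add atoms: lithium hydroxide, [Li+].[OH-]
Why: Saponification of a methyl ester; the β,β-disubstituted enoate should not isomerise and the TBDPS ether is stable to LiOH at room temperature.

Step 6
Reactants: 9 (2E)-3-(TBDPS-oxymethyl)hepta-2,6-dienoic acid; 10 potassium mono-tert-butyl malonate
Product: 13 tert-butyl (4E)-3-oxo-5-(TBDPS-oxymethyl)nona-4,8-dienoate, via acyl imidazolide 11 (not isolated), via acylmalonic half-ester 12 (not isolated)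
Conditions: CDI, THF, rt; then 10, MgCl2, Et3N, MeCN, rt to 40 °C; 1 M HCl
Reagents that add atoms: none
Why: Masamune–Brooks chain extension: the acyl imidazolide C-acylates the magnesium malonate and the acylmalonic acid decarboxylates on acidification, giving the β-keto ester (C6 ketone, C7, C8 ester) without strong base.

Step 7
Reactants: 13 tert-butyl (4E)-3-oxo-5-(TBDPS-oxymethyl)nona-4,8-dienoate; 14 methyl bromoacetate
Product: 15 1-tert-butyl 4-methyl 2-[(2E)-3-(TBDPS-oxymethyl)hepta-2,6-dienoyl]butanedioate (racemic at C7)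
Conditions: K2CO3, acetone, rt (1.0 equiv of 14)
Reagents that add atoms: none
Why: C-alkylation of a β-keto ester enolate with an α-bromo ester attaches the C11–C12 arm to C7; the new centre is deliberately left racemic and labile.

Step 8
Reactants: 15 1-tert-butyl 4-methyl 2-[(2E)-3-(TBDPS-oxymethyl)hepta-2,6-dienoyl]butanedioate
Product: 17 tert-butyl (2R,3R)-5-oxo-2-[(1E)-2-(TBDPS-oxymethyl)hexa-1,5-dien-1-yl]oxolane-3-carboxylate (cis-lactone), via hydroxy diester 16 (not isolated)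
Conditions: NADPH-dependent ketoreductase (panel-selected), NADP+ (cat.), i-PrOH, potassium phosphate buffer pH 7.0/DMSO, 30 °C; extraction; then CSA (cat.), CH2Cl2, rt
Reagents that add atoms: none
Why: The enzyme-bound NADPH delivers hydride to one face of the C6 carbonyl of the (7R) epimer of 15 only, while C7 epimerises through the enol of the β-keto ester in the neutral buffer, so the whole racemate should be funnelled into the (6R,7R) anti hydroxy diester 16 (hydride regenerated from isopropanol); this is the known ketoreductase dynamic kinetic resolution of α-substituted β-keto esters, applied here to a 2-acylsuccinate. Under acid catalysis O6 then adds to the C12 methyl ester carbonyl and methanol is expelled, a 5-exo-trig acyl substitution that closes the γ-lactone O–C6–C7–C11–C12. C6 is set by the facial selectivity of the enzyme and C7 by its choice between the two interconverting epimers; the anti relationship of 16 becomes the cis arrangement of the C5 alkenyl and C8 ester groups on the lactone. The step needs 1,2- and not 1,4-reduction of the enone, which a carbonyl reductase without ene-reductase activity provides, and it needs lactonisation through O6–C12 only, which is secured because C8 is an ester that the enzyme leaves alone and that O6 could reach only through a four-membered ring. After the reduction C7 is still α to the C8 ester and β to the lactone oxygen, so 16 and 17 are kept away from base to avoid epimerisation to the trans lactone or β-elimination.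

Step 9
Reactants: 17 tert-butyl (2R,3R)-5-oxo-2-[(1E)-2-(TBDPS-oxymethyl)hexa-1,5-dien-1-yl]oxolane-3-carboxylate
Product: 18 (2R,3R)-5-oxo-2-[(1E)-2-(TBDPS-oxymethyl)hexa-1,5-dien-1-yl]oxolane-3-carboxylic acid
Conditions: TFA/CH2Cl2 (1:4), 0 °C
Reagents that add atoms: none
Why: Acidolysis of the tert-butyl ester with loss of isobutene; acid does not enolise C7, and the TBDPS ether and the lactone should survive.

Step 10
Reactants: 18 (2R,3R)-5-oxo-2-[(1E)-2-(TBDPS-oxymethyl)hexa-1,5-dien-1-yl]oxolane-3-carboxylic acid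
Product: 20 (2R,3R)-5-oxo-2-[(1E)-2-(TBDPS-oxymethyl)hexa-1,5-dien-1-yl]oxolane-3-carbaldehyde, via acid chloride 19 (not isolated)
Conditions: (COCl)2, DMF (cat.), CH2Cl2, 0 °C; evaporate; LiAlH(OtBu)3 (1.05 equiv), THF, −78 °C; used at once
Reagents that add atoms: none
Why: Acid chloride formation and partial reduction with the hindered hydride LiAlH(OtBu)3 stops at the aldehyde and leaves the lactone alone; no base is present, so C7 should keep its configuration.

Step 11
Reactants: 21 3-chloro-2-(chloromethyl)prop-1-ene; 22 (4-methoxyphenyl)methanol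
Product: 24 1-({[2-(chloromethyl)prop-2-en-1-yl]oxy}methyl)-4-methoxybenzene, via sodium alkoxide 23 (not isolated)
Conditions: NaH, THF, 0 °C; then 21 (3 equiv), Bu4NI (cat.), rt
Reagents that add atoms: none
Why: Williamson ether synthesis on an allylic chloride; the excess of the dichloride suppresses double substitution.

Step 12
Reactants: 24 1-({[2-(chloromethyl)prop-2-en-1-yl]oxy}methyl)-4-methoxybenzene
Product: 25 2-{2-[(PMB-oxy)methyl]prop-2-en-1-yl}-4,4,5,5-tetramethyl-1,3,2-dioxaborolane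
Conditions: B2pin2, Pd2(dba)3 (2.5 mol %), THF, 60 °C
Reagents that add atoms: bis(pinacolato)diboron, CC1(C)OB(OC1(C)C)B1OC(C)(C)C(C)(C)O1
Why: Palladium-catalysed borylation of an allylic chloride (Miyaura-type); the two allyl termini are equivalent, so regiochemistry is not an issue.

Step 13
Reactants: 20 (2R,3R)-5-oxo-2-[(1E)-2-(TBDPS-oxymethyl)hexa-1,5-dien-1-yl]oxolane-3-carbaldehyde; 25 2-{2-[(PMB-oxy)methyl]prop-2-en-1-yl}-4,4,5,5-tetramethyl-1,3,2-dioxaborolane
Product: 27 (4S,5R)-4-[(1S)-1-hydroxy-3-(PMB-oxymethyl)but-3-en-1-yl]-5-[(1E)-2-(TBDPS-oxymethyl)hexa-1,5-dien-1-yl]oxolan-2-one, via pinacol borate ester 26 (not isolated)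
Conditions: (S)-TRIP phosphoric acid (10 mol %), 4 Å MS, toluene, −30 °C; then pH 7 buffer
Reagents that add atoms: none
Why: Chiral phosphoric acid-catalysed allylboration through a closed six-membered chair transition state; the catalyst selects the aldehyde face and sets C8 ((S)-catalyst for 8S, assigned by analogy with simple aldehydes), and the acid-only conditions spare the base-labile C7 centre.

Step 14
Reactants: 27 (4S,5R)-4-[(1S)-1-hydroxy-3-(PMB-oxymethyl)but-3-en-1-yl]-5-[(1E)-2-(TBDPS-oxymethyl)hexa-1,5-dien-1-yl]oxolan-2-one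
Product: 28 8-O-triethylsilyl ether of 27
Conditions: TESOTf, 2,6-lutidine, CH2Cl2, −78 °C
Reagents that add atoms: triethylsilyl trifluoromethanesulfonate, CC[Si](CC)(CC)OS(=O)(=O)C(F)(F)F
Why: Silylation of the hindered secondary alcohol; masking O8 prevents 6,12 to 8,12 translactonisation and keeps the angelate away from the enolate chemistry of step 16.

Step 15
Reactants: 28 8-O-triethylsilyl ether of 27
Product: 29 (3aR,4S,6E,10E,11aR)-6-(PMB-oxymethyl)-10-(TBDPS-oxymethyl)-4-(triethylsilyloxy)-3a,4,5,8,9,11a-hexahydrocyclodeca[b]furan-2(3H)-one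
Conditions: second-generation Hoveyda–Grubbs catalyst RuCl2(H2IMes)(=CH-C6H4-2-OiPr) (10 mol %), toluene (1 mM), 80 °C
Reagents that add atoms: none
Why: Ring-closing metathesis: the ruthenium alkylidene formed at the monosubstituted C1 alkene closes onto the 1,1-disubstituted C10 alkene with loss of ethene; the cis-fused lactone and the ring-cis C4=C5 bond hold both arms on one face, and only the ring-cis C1=C10 geometry (E by CIP) should fit the ten-membered ring.

Step 16
Reactants: 29 (3aR,4S,6E,10E,11aR)-6-(PMB-oxymethyl)-10-(TBDPS-oxymethyl)-4-(triethylsilyloxy)-3a,4,5,8,9,11a-hexahydrocyclodeca[b]furan-2(3H)-one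
Product: 33 (3aR,4S,6E,10E,11aR)-3-methylidene-6-(PMB-oxymethyl)-10-(TBDPS-oxymethyl)-4-(triethylsilyloxy)-3a,4,5,8,9,11a-hexahydrocyclodeca[b]furan-2(3H)-one, via lithium enolate 30 (not isolated), via Mannich base 31 (not isolated), via trimethylammonium iodide 32 (not isolated)
Conditions: LDA, THF, −78 °C; CH2=NMe2+ I−, −78 to 0 °C; MeI, MeOH, rt; NaHCO3 (aq.), CH2Cl2, rt
Reagents that add atoms: Eschenmoser's salt, C=[N+](C)C.[I-]
Why: α-Methylenation by Mannich reaction of the lactone enolate, N-methylation and E1cB elimination of trimethylamine; C11 is the only enolisable position because no other ester is present at this stage.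

Step 17
Reactants: 33 (3aR,4S,6E,10E,11aR)-3-methylidene-6-(PMB-oxymethyl)-10-(TBDPS-oxymethyl)-4-(triethylsilyloxy)-3a,4,5,8,9,11a-hexahydrocyclodeca[b]furan-2(3H)-one
Product: 34 (3aS,4S,6E,10E,11aR)-4-hydroxy-3-methylidene-6-(PMB-oxymethyl)-10-(TBDPS-oxymethyl)-3a,4,5,8,9,11a-hexahydrocyclodeca[b]furan-2(3H)-one
Conditions: PPTS, MeOH/CH2Cl2, 0 °C
Reagents that add atoms: none
Why: Acid-catalysed methanolysis removes the TES ether selectively in the presence of the much more robust TBDPS ether and the PMB ether.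

Step 18
Reactants: 34 (3aS,4S,6E,10E,11aR)-4-hydroxy-3-methylidene-6-(PMB-oxymethyl)-10-(TBDPS-oxymethyl)-3a,4,5,8,9,11a-hexahydrocyclodeca[b]furan-2(3H)-one; 35 angelic acid
Product: 37 (3aS,4S,6E,10E,11aR)-3-methylidene-2-oxo-6-(PMB-oxymethyl)-10-(TBDPS-oxymethyl)-2,3,3a,4,5,8,9,11a-octahydrocyclodeca[b]furan-4-yl (2Z)-2-methylbut-2-enoate, via mixed anhydride 36 (not isolated)
Conditions: 35, 2,4,6-Cl3C6H2COCl, Et3N, toluene, rt; then 34, toluene, 80 °C
Reagents that add atoms: none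
Why: Yamaguchi esterification through the mixed anhydride, run without DMAP so that the (Z)-angelate should not isomerise to the tiglate; the weak amine base does not open or migrate the lactone.

Step 19
Reactants: 37 (3aS,4S,6E,10E,11aR)-3-methylidene-2-oxo-6-(PMB-oxymethyl)-10-(TBDPS-oxymethyl)-2,3,3a,4,5,8,9,11a-octahydrocyclodeca[b]furan-4-yl (2Z)-2-methylbut-2-enoate
Product: 38 (3aS,4S,6E,10E,11aR)-6-(hydroxymethyl)-3-methylidene-2-oxo-10-(TBDPS-oxymethyl)-2,3,3a,4,5,8,9,11a-octahydrocyclodeca[b]furan-4-yl (2Z)-2-methylbut-2-enoate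
Conditions: DDQ, CH2Cl2/pH 7 buffer, 0 °C
Reagents that add atoms: none
Why: Oxidative cleavage of the PMB ether by DDQ (benzylic hydride abstraction, hydrolysis of the hemiacetal) frees O14 only.

Step 20
Reactants: 38 (3aS,4S,6E,10E,11aR)-6-(hydroxymethyl)-3-methylidene-2-oxo-10-(TBDPS-oxymethyl)-2,3,3a,4,5,8,9,11a-octahydrocyclodeca[b]furan-4-yl (2Z)-2-methylbut-2-enoate
Product: 39 (3aS,4S,6E,10E,11aR)-6-formyl-3-methylidene-2-oxo-10-(TBDPS-oxymethyl)-2,3,3a,4,5,8,9,11a-octahydrocyclodeca[b]furan-4-yl (2Z)-2-methylbut-2-enoate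
Conditions: MnO2, CH2Cl2, rt
Reagents that add atoms: none
Why: MnO2 oxidation of the only free allylic alcohol gives the C14 enal with retention of the C1=C10 geometry.

Step 21
Reactants: 39 (3aS,4S,6E,10E,11aR)-6-formyl-3-methylidene-2-oxo-10-(TBDPS-oxymethyl)-2,3,3a,4,5,8,9,11a-octahydrocyclodeca[b]furan-4-yl (2Z)-2-methylbut-2-enoate
Product: 40 (3aS,4S,6E,10E,11aR)-6-formyl-10-(hydroxymethyl)-3-methylidene-2-oxo-2,3,3a,4,5,8,9,11a-octahydrocyclodeca[b]furan-4-yl (2Z)-2-methylbut-2-enoate (CNP0173211.3)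
Conditions: HF·pyridine, pyridine, THF, 0 °C to rt
Reagents that add atoms: none
Why: Fluoride-mediated desilylation under buffered, non-basic conditions frees O15 without touching the enal, the α-methylene lactone or the angelate.

**Compound list**
1 | prop-2-yn-1-ol | C#CCO | starting material
2 | tert-butyl(diphenyl)(prop-2-yn-1-yloxy)silane | C#CCO[Si](c1ccccc1)(c1ccccc1)C(C)(C)C | intermediate
3 | lithium acetylide of 2 | [Li]C#CCO[Si](c1ccccc1)(c1ccccc1)C(C)(C)C | intermediate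
4 | methyl 4-(TBDPS-oxy)but-2-ynoate | COC(=O)C#CCO[Si](c1ccccc1)(c1ccccc1)C(C)(C)C | intermediate
5 | methyl (2Z)-3-iodo-4-(TBDPS-oxy)but-2-enoate | COC(=O)/C=C(I)/CO[Si](c1ccccc1)(c1ccccc1)C(C)(C)C | intermediate
6 | but-3-en-1-ylzinc bromide | C=CCC[Zn]Br | starting material
7 | methyl (2E)-3-(TBDPS-oxymethyl)hepta-2,6-dienoate | COC(=O)/C=C(/CO[Si](c1ccccc1)(c1ccccc1)C(C)(C)C)CCC=C | intermediate
8 | lithium (2E)-3-(TBDPS-oxymethyl)hepta-2,6-dienoate | [Li+].[O-]C(=O)/C=C(/CO[Si](c1ccccc1)(c1ccccc1)C(C)(C)C)CCC=C | intermediate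
9 | (2E)-3-(TBDPS-oxymethyl)hepta-2,6-dienoic acid | OC(=O)/C=C(/CO[Si](c1ccccc1)(c1ccccc1)C(C)(C)C)CCC=C | intermediate
10 | potassium mono-tert-butyl malonate | [K+].[O-]C(=O)CC(=O)OC(C)(C)C | starting material
11 | 1-[(2E)-3-(TBDPS-oxymethyl)hepta-2,6-dienoyl]imidazole | O=C(/C=C(/CO[Si](c1ccccc1)(c1ccccc1)C(C)(C)C)CCC=C)n1ccnc1 | intermediate
12 | 3-tert-butoxy-3-oxo-2-[(2E)-3-(TBDPS-oxymethyl)hepta-2,6-dienoyl]propanoic acid (present as magnesium chelate) | OC(=O)C(C(=O)OC(C)(C)C)C(=O)/C=C(/CO[Si](c1ccccc1)(c1ccccc1)C(C)(C)C)CCC=C | intermediate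
13 | tert-butyl (4E)-3-oxo-5-(TBDPS-oxymethyl)nona-4,8-dienoate | CC(C)(C)OC(=O)CC(=O)/C=C(/CO[Si](c1ccccc1)(c1ccccc1)C(C)(C)C)CCC=C | intermediate
14 | methyl bromoacetate | COC(=O)CBr | starting material
15 | 1-tert-butyl 4-methyl 2-[(2E)-3-(TBDPS-oxymethyl)hepta-2,6-dienoyl]butanedioate (racemic at C7) | CC(C)(C)OC(=O)C(CC(=O)OC)C(=O)/C=C(/CO[Si](c1ccccc1)(c1ccccc1)C(C)(C)C)CCC=C | intermediate
16 | 1-tert-butyl 4-methyl (2R)-2-[(1R,2E)-1-hydroxy-3-(TBDPS-oxymethyl)hepta-2,6-dien-1-yl]butanedioate (anti) | COC(=O)C[C@@H](C(=O)OC(C)(C)C)[C@H](O)/C=C(/CO[Si](c1ccccc1)(c1ccccc1)C(C)(C)C)CCC=C | intermediate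
17 | tert-butyl (2R,3R)-5-oxo-2-[(1E)-2-(TBDPS-oxymethyl)hexa-1,5-dien-1-yl]oxolane-3-carboxylate (cis) | C1C(=O)O[C@H](/C=C(/CO[Si](c2ccccc2)(c2ccccc2)C(C)(C)C)CCC=C)[C@@H]1C(=O)OC(C)(C)C | intermediate
18 | (2R,3R)-5-oxo-2-[(1E)-2-(TBDPS-oxymethyl)hexa-1,5-dien-1-yl]oxolane-3-carboxylic acid | C1C(=O)O[C@H](/C=C(/CO[Si](c2ccccc2)(c2ccccc2)C(C)(C)C)CCC=C)[C@@H]1C(=O)O | intermediate
19 | (2R,3R)-5-oxo-2-[(1E)-2-(TBDPS-oxymethyl)hexa-1,5-dien-1-yl]oxolane-3-carbonyl chloride | C1C(=O)O[C@H](/C=C(/CO[Si](c2ccccc2)(c2ccccc2)C(C)(C)C)CCC=C)[C@@H]1C(Cl)=O | intermediate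
20 | (2R,3R)-5-oxo-2-[(1E)-2-(TBDPS-oxymethyl)hexa-1,5-dien-1-yl]oxolane-3-carbaldehyde | C1C(=O)O[C@H](/C=C(/CO[Si](c2ccccc2)(c2ccccc2)C(C)(C)C)CCC=C)[C@@H]1C=O | intermediate
21 | 3-chloro-2-(chloromethyl)prop-1-ene | C=C(CCl)CCl | starting material
22 | (4-methoxyphenyl)methanol | COc1ccc(CO)cc1 | starting material
23 | sodium (4-methoxyphenyl)methanolate | [Na+].[O-]Cc1ccc(OC)cc1 | intermediate
24 | 1-({[2-(chloromethyl)prop-2-en-1-yl]oxy}methyl)-4-methoxybenzene | C=C(CCl)COCc1ccc(OC)cc1 | intermediate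
25 | 2-{2-[(PMB-oxy)methyl]prop-2-en-1-yl}-4,4,5,5-tetramethyl-1,3,2-dioxaborolane | C=C(COCc1ccc(OC)cc1)CB1OC(C)(C)C(C)(C)O1 | intermediate
26 | pinacol borate ester of 27 (O8–B) | C1C(=O)O[C@H](/C=C(/CO[Si](c2ccccc2)(c2ccccc2)C(C)(C)C)CCC=C)[C@@H]1[C@@H](OB1OC(C)(C)C(C)(C)O1)CC(=C)COCc1ccc(OC)cc1 | intermediate
27 | (4S,5R)-4-[(1S)-1-hydroxy-3-(PMB-oxymethyl)but-3-en-1-yl]-5-[(1E)-2-(TBDPS-oxymethyl)hexa-1,5-dien-1-yl]oxolan-2-one | C1C(=O)O[C@H](/C=C(/CO[Si](c2ccccc2)(c2ccccc2)C(C)(C)C)CCC=C)[C@@H]1[C@@H](O)CC(=C)COCc1ccc(OC)cc1 | intermediate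
28 | 8-O-triethylsilyl ether of 27 (configuration unchanged) | C1C(=O)O[C@H](/C=C(/CO[Si](c2ccccc2)(c2ccccc2)C(C)(C)C)CCC=C)[C@@H]1[C@@H](O[Si](CC)(CC)CC)CC(=C)COCc1ccc(OC)cc1 | intermediate
29 | (3aR,4S,6E,10E,11aR)-6-(PMB-oxymethyl)-10-(TBDPS-oxymethyl)-4-(triethylsilyloxy)-3a,4,5,8,9,11a-hexahydrocyclodeca[b]furan-2(3H)-one (cis-fused, both ring alkenes ring-cis) | C1C(=O)O[C@@H]2/C=C(/CO[Si](c3ccccc3)(c3ccccc3)C(C)(C)C)CC/C=C(/COCc3ccc(OC)cc3)C[C@H](O[Si](CC)(CC)CC)[C@H]12 | intermediate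
30 | lithium enolate of 29 (C11=C12) | C1=C([O-])O[C@@H]2/C=C(/CO[Si](c3ccccc3)(c3ccccc3)C(C)(C)C)CC/C=C(/COCc3ccc(OC)cc3)C[C@H](O[Si](CC)(CC)CC)[C@H]12.[Li+] | intermediate
31 | 11-(dimethylaminomethyl) derivative of 29 (C11 epimers, C11 not defined) | CN(C)CC1C(=O)O[C@@H]2/C=C(/CO[Si](c3ccccc3)(c3ccccc3)C(C)(C)C)CC/C=C(/COCc3ccc(OC)cc3)C[C@H](O[Si](CC)(CC)CC)[C@H]12 | intermediate
32 | 11-(trimethylammoniomethyl) iodide of 29 (C11 not defined) | C[N+](C)(C)CC1C(=O)O[C@@H]2/C=C(/CO[Si](c3ccccc3)(c3ccccc3)C(C)(C)C)CC/C=C(/COCc3ccc(OC)cc3)C[C@H](O[Si](CC)(CC)CC)[C@H]12.[I-] | intermediate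
33 | (3aR,4S,6E,10E,11aR)-3-methylidene-6-(PMB-oxymethyl)-10-(TBDPS-oxymethyl)-4-(triethylsilyloxy)-3a,4,5,8,9,11a-hexahydrocyclodeca[b]furan-2(3H)-one | C=C1C(=O)O[C@@H]2/C=C(/CO[Si](c3ccccc3)(c3ccccc3)C(C)(C)C)CC/C=C(/COCc3ccc(OC)cc3)C[C@H](O[Si](CC)(CC)CC)[C@H]12 | intermediate
34 | (3aS,4S,6E,10E,11aR)-4-hydroxy-3-methylidene-6-(PMB-oxymethyl)-10-(TBDPS-oxymethyl)-3a,4,5,8,9,11a-hexahydrocyclodeca[b]furan-2(3H)-one | C=C1C(=O)O[C@@H]2/C=C(/CO[Si](c3ccccc3)(c3ccccc3)C(C)(C)C)CC/C=C(/COCc3ccc(OC)cc3)C[C@H](O)[C@H]12 | intermediate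
35 | angelic acid, (2Z)-2-methylbut-2-enoic acid | C/C=C(/C)C(=O)O | starting material
36 | (2Z)-2-methylbut-2-enoic 2,4,6-trichlorobenzoic anhydride | C/C=C(/C)C(=O)OC(=O)c1c(Cl)cc(Cl)cc1Cl | intermediate
37 | (3aS,4S,6E,10E,11aR)-3-methylidene-2-oxo-6-(PMB-oxymethyl)-10-(TBDPS-oxymethyl)-2,3,3a,4,5,8,9,11a-octahydrocyclodeca[b]furan-4-yl (2Z)-2-methylbut-2-enoate | C=C1C(=O)O[C@@H]2/C=C(/CO[Si](c3ccccc3)(c3ccccc3)C(C)(C)C)CC/C=C(/COCc3ccc(OC)cc3)C[C@H](OC(=O)/C(C)=C\C)[C@H]12 | intermediate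
38 | (3aS,4S,6E,10E,11aR)-6-(hydroxymethyl)-3-methylidene-2-oxo-10-(TBDPS-oxymethyl)-2,3,3a,4,5,8,9,11a-octahydrocyclodeca[b]furan-4-yl (2Z)-2-methylbut-2-enoate | C=C1C(=O)O[C@@H]2/C=C(/CO[Si](c3ccccc3)(c3ccccc3)C(C)(C)C)CC/C=C(/CO)C[C@H](OC(=O)/C(C)=C\C)[C@H]12 | intermediate
39 | (3aS,4S,6E,10E,11aR)-6-formyl-3-methylidene-2-oxo-10-(TBDPS-oxymethyl)-2,3,3a,4,5,8,9,11a-octahydrocyclodeca[b]furan-4-yl (2Z)-2-methylbut-2-enoate | C=C1C(=O)O[C@@H]2/C=C(/CO[Si](c3ccccc3)(c3ccccc3)C(C)(C)C)CC/C=C(/C=O)C[C@H](OC(=O)/C(C)=C\C)[C@H]12 | intermediate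
40 | (3aS,4S,6E,10E,11aR)-6-formyl-10-(hydroxymethyl)-3-methylidene-2-oxo-2,3,3a,4,5,8,9,11a-octahydrocyclodeca[b]furan-4-yl (2Z)-2-methylbut-2-enoate (6R,7S,8S in germacranolide numbering) | C=C1C(=O)O[C@@H]2/C=C(/CO)CC/C=C(/C=O)C[C@H](OC(=O)/C(C)=C\C)[C@H]12 | target

**Step count and risk**
Total: 21 steps. Longest linear sequence: 19 steps (steps 1–10 and 13–21; steps 11–12 make the allylboronate).

Steps most likely to fail:

1. Step 8 (key step). The hindered, lipophilic enone may not be turned over by any panel member, or the enzyme may reduce both C7 epimers at comparable rates, so that the dynamic resolution is lost and trans lactone forms beside cis. Fallback, setting out from 13 and returning at 16 (and so 17): the two centres are set one after the other by chemical means. Asymmetric transfer hydrogenation of the ketone of 13 (RuCl(p-cymene)[(S,S)-TsDPEN], HCO2H/Et3N, rt), with the alkenyl group in the role of the aryl group of the usual substrates, should give tert-butyl (3S,4E)-3-hydroxy-5-(TBDPS-oxymethyl)nona-4,8-dienoate F1. Fráter–Seebach alkylation of its dianion (LDA 2.2 equiv, THF/DMPU, −78 to −30 °C, then 14, cold AcOH quench) introduces the C11–C12 arm anti to the chelated alkoxide and gives 16, which is lactonised to 17 as in step 8.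

2. Step 15. The alkylidene formed at C1 may engage the hindered 1,1-disubstituted allyl ether too slowly, so that intermolecular metathesis through the monosubstituted alkene (oligomerisation) outruns closure of the strained ten-membered ring. Fallback, setting out from 28 and returning at 29: the ring is closed on an electron-poor 2-substituted acrolein, a partner class for which metathesis with monosubstituted alkenes to (E)-2-alkylenals is dependable and not readily reversed. DDQ (CH2Cl2/pH 7 buffer) removes the PMB group of 28 to give the C14 allylic alcohol F2; MnO2 gives the 2-substituted acrolein F3; ring-closing metathesis (same ruthenium catalyst, toluene, 1 mM, 80 °C) should give the ring-closed enal F4; Luche reduction (NaBH4, CeCl3·7H2O, MeOH, −40 °C) gives the ring-closed C14 alcohol F5; 4-methoxybenzyl trichloroacetimidate with La(OTf)3 (cat.) in toluene returns 29.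

3. Step 13. Catalyst control may not override the intrinsic facial preference of the α-branched aldehyde (the Felkin–Anh model favours the C8 epimer, so this is the mismatched case), and 20 may epimerise at C7 or eliminate the C6 carboxylate while the slow addition proceeds. Fallback, setting out from 20 and returning at 27: C8 is set by ketone reduction instead of by C–C bond formation. Uncatalysed addition of 25 to 20 (toluene, rt) gives, through the borate esters F6, the homoallylic alcohols F7 as a mixture of C8 epimers; Dess–Martin periodinane (CH2Cl2, 0 °C) gives the β,γ-unsaturated C8 ketone F8; Corey–Bakshi–Shibata reduction ((R)-2-methyl-CBS-oxazaborolidine, catecholborane, toluene, −78 °C), with the ring-bearing C7 as the large and C9H2 as the small substituent, should deliver 27.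

Further compounds
F1 | step 8 | tert-butyl (3S,4E)-3-hydroxy-5-(TBDPS-oxymethyl)nona-4,8-dienoate | CC(C)(C)OC(=O)C[C@H](O)/C=C(/CO[Si](c1ccccc1)(c1ccccc1)C(C)(C)C)CCC=C
F2 | step 15 | (4R,5R)-4-[(1S)-3-(hydroxymethyl)-1-(triethylsilyloxy)but-3-en-1-yl]-5-[(1E)-2-(TBDPS-oxymethyl)hexa-1,5-dien-1-yl]oxolan-2-one | C1C(=O)O[C@H](/C=C(/CO[Si](c2ccccc2)(c2ccccc2)C(C)(C)C)CCC=C)[C@@H]1[C@@H](O[Si](CC)(CC)CC)CC(=C)CO
F3 | step 15 | (4R,5R)-4-[(1S)-3-formyl-1-(triethylsilyloxy)but-3-en-1-yl]-5-[(1E)-2-(TBDPS-oxymethyl)hexa-1,5-dien-1-yl]oxolan-2-one | C1C(=O)O[C@H](/C=C(/CO[Si](c2ccccc2)(c2ccccc2)C(C)(C)C)CCC=C)[C@@H]1[C@@H](O[Si](CC)(CC)CC)CC(=C)C=O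
F4 | step 15 | (3aR,4S,6E,10E,11aR)-2-oxo-10-(TBDPS-oxymethyl)-4-(triethylsilyloxy)-2,3,3a,4,5,8,9,11a-octahydrocyclodeca[b]furan-6-carbaldehyde | C1C(=O)O[C@@H]2/C=C(/CO[Si](c3ccccc3)(c3ccccc3)C(C)(C)C)CC/C=C(/C=O)C[C@H](O[Si](CC)(CC)CC)[C@H]12
F5 | step 15 | (3aR,4S,6E,10E,11aR)-6-(hydroxymethyl)-10-(TBDPS-oxymethyl)-4-(triethylsilyloxy)-3a,4,5,8,9,11a-hexahydrocyclodeca[b]furan-2(3H)-one | C1C(=O)O[C@@H]2/C=C(/CO[Si](c3ccccc3)(c3ccccc3)C(C)(C)C)CC/C=C(/CO)C[C@H](O[Si](CC)(CC)CC)[C@H]12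
F6 | step 13 | pinacol borate esters of F7 (C8 epimer mixture) | C1C(=O)O[C@H](/C=C(/CO[Si](c2ccccc2)(c2ccccc2)C(C)(C)C)CCC=C)[C@@H]1C(OB1OC(C)(C)C(C)(C)O1)CC(=C)COCc1ccc(OC)cc1
F7 | step 13 | 27 together with its C8 epimer (C8 not defined) | C1C(=O)O[C@H](/C=C(/CO[Si](c2ccccc2)(c2ccccc2)C(C)(C)C)CCC=C)[C@@H]1C(O)CC(=C)COCc1ccc(OC)cc1
F8 | step 13 | (4R,5R)-4-[3-(PMB-oxymethyl)but-3-enoyl]-5-[(1E)-2-(TBDPS-oxymethyl)hexa-1,5-dien-1-yl]oxolan-2-one | C1C(=O)O[C@H](/C=C(/CO[Si](c2ccccc2)(c2ccccc2)C(C)(C)C)CCC=C)[C@@H]1C(=O)CC(=C)COCc1ccc(OC)cc1
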